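Ring B is disconnected at C5–C6 and C9–C10 by an enantioselective Diels–Alder reaction between an achiral ring A dienophile, a 3-oxocyclohex-1-ene-1-carboxylate (C4 as ketone, C20 as ester on C10), and a 2-silyloxy diene carrying C6–C9 and C11–C12. One operation closes ring B and sets the quaternary C10. It exploits that C5 and C9 of the target lie α to latent carbonyls at C4 (later the quaternary ester carbon) and C8 (later the exocyclic methylene carbon): both are equilibrated afterwards, so the cis-fused, endo adduct funnels into the trans-decalin with equatorial side chain.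

Key step: step 4

Remark on the chemistry: positions are given in labdane numbering (ring A = C1–C5, C10; ring B = C5–C10; C17 = methylene carbon on C8; C18 = methyl and C19 = ester carbon on C4; C20 = carbonyl carbon on C10; C11–C16 = side chain). β is the face of the C20 substituent, α the opposite face. The target is (4S,5R,9S,10S). 3-Oxocyclohex-1-ene-1-carboxylic acid is assumed to be purchasable.

Step 1
Reactants: 1 4-chlorobutanoyl chloride; 2 tributyl(vinyl)stannane
Product: 3 6-chlorohex-1-en-3-one
Conditions: PdCl2(PPh3)2 (2 mol %), THF, 50 °C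
Reagents that add atoms: none
Why: Stille acylation couples the acyl chloride chemoselectively (the primary alkyl chloride is inert) and should give the vinyl ketone that holds C6–C9, C11 and C12.

Step 2
Reactants: 3 6-chlorohex-1-en-3-one
Product: 4 (Z)-2-silyloxy diene
Conditions: i-Pr3SiOSO2CF3, Et3N, CH2Cl2, −78 to 0 °C
Reagents that add atoms: triisopropylsilyl trifluoromethanesulfonate, CC(C)[Si](C(C)C)(C(C)C)OS(=O)(=O)C(F)(F)F
Why: Soft enolisation (silyl enol ether formation) at the only enolisable carbon, C9, should give the thermodynamically preferred Z enol ether, in which the chloroethyl chain sits on the reactive outside position of the diene.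

Step 3
Reactants: 5 3-oxocyclohex-1-ene-1-carboxylic acid
Product: 6 2-(trimethylsilyl)ethyl 3-oxocyclohex-1-ene-1-carboxylate
Conditions: Me3SiCH2CH2OH, DCC, DMAP (cat.), CH2Cl2, 0 °C to rt
Reagents that add atoms: 2-(trimethylsilyl)ethanol, C[Si](C)(C)CCO
Why: Steglich esterification installs a fluoride-labile ester that keeps C20 distinguishable from the later C19 methyl ester.

Step 4
Reactants: 6 2-(trimethylsilyl)ethyl 3-oxocyclohex-1-ene-1-carboxylate; 4 (Z)-2-silyloxy diene
Product: 8 trans-fused ketone, via cis-fused cycloadduct 7 (not isolated)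
Conditions: (S)-3,3-diphenyl-1-(o-tolyl)tetrahydropyrrolo[1,2-c][1,3,2]oxazaborole activated with HN(SO2CF3)2 (20 mol %), CH2Cl2, −78 to −20 °C; then Et3N, concentrate; DBU, toluene, rt
Reagents that add atoms: none
Why: The chiral oxazaborolidinium ion binds the ring A ketone oxygen and lowers the LUMO of the C5=C10 bond, so the silyloxy diene adds in a concerted, asynchronous normal-demand [4+2] cycloaddition; the closest known reaction type is the oxazaborolidinium-catalysed Diels–Alder reaction of 2-silyloxy dienes with cyclic enones. Ring B is closed in the suprafacial (π4s + π2s) mode, C9 (the nucleophilic β-carbon of the enol ether) bonding to C10 (β to the ketone) and C6 to C5. C10 is set by the catalyst, which should expose the face that is Si at C10 (the (R)-catalyst is used if the opposite sense is found). C5 is first formed cis by suprafacial addition to the ring A alkene and is then epimerised by DBU through the C4 enolate to the more stable trans fusion, while C9 comes from the endo transition state (C11 anti to the ester) and is provisional because it is equilibrated in step 10. The step needs regioselectivity and enantiofacial selectivity: the first is secured by the Lewis-acid-bound ketone, which as the stronger acceptor makes C10 the electrophilic terminus against the directing effect of the ester, the second by the catalyst because the dienophile is achiral. The trans preference at C5 rests on the trigonal centres C4 and C8, which remove two of the 1,3-diaxial contacts of the axial C10 ester.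

Step 5
Reactants: 8 trans-fused ketone
Product: 9 Δ3 enol triflate
Conditions: KN(SiMe3)2, THF, −78 °C; then PhN(SO2CF3)2, −78 to 0 °C
Reagents that add atoms: N-phenylbis(trifluoromethanesulfonimide), O=S(=O)(N(c1ccccc1)S(=O)(=O)C(F)(F)F)C(F)(F)F
Why: Kinetic enolate formation and O-triflation should occur at the C3 methylene and not at the hindered C5 methine, so the equilibrated C5 centre is left untouched.

Step 6
Reactants: 9 Δ3 enol triflate
Product: 10 Δ3 unsaturated diester
Conditions: Pd(OAc)2 (5 mol %), PPh3, CO (1 atm), Et3N, MeOH/DMF, 60 °C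
Reagents that add atoms: carbon monoxide, [C-]#[O+]; methanol, CO
Why: Palladium-catalysed methoxycarbonylation of the vinyl triflate installs C19 directly as the methyl ester of the target.

Step 7
Reactants: 10 Δ3 unsaturated diester
Product: 12 C4-methylated diester, via lithium ester enolate 11 (not isolated)
Conditions: Li[HB(s-Bu)3], THF, −78 °C; then MeI, DMPU, −78 to 0 °C
Reagents that add atoms: iodomethane, CI
Why: Reductive alkylation (conjugate hydride addition at C3, then enolate methylation) should set the quaternary C4 by substrate control, MeI entering on the α face anti to the 1,3-diaxial C10 ester so that C18 is α and C19 is β.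

Step 8
Reactants: 13 3-bromooxolan-2-one
Product: 14 3-(phenylsulfanyl)oxolan-2-one
Conditions: PhSH, Et3N, CH2Cl2, 0 °C to rt
Reagents that add atoms: benzenethiol, Sc1ccccc1
Why: SN2 displacement of the activated α-bromide by thiolate gives the sulfur-stabilised lactone that serves as a masked butenolide.

Step 9
Reactants: 12 C4-methylated diester; 14 3-(phenylsulfanyl)oxolan-2-one
Product: 15 sulfanyl lactone
Conditions: NaH, DMF, 0 °C (14); then 12, n-Bu4NI (cat.), 50 °C
Reagents that add atoms: none
Why: Enolate alkylation of the sulfur-stabilised lactone by the primary chloride (iodide catalysis) forms the C12–C13 bond; the new C13 centre is uncontrolled and is removed in step 13.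

Step 10
Reactants: 15 sulfanyl lactone
Product: 17 keto acid, via C9-epimeric keto acid 16 (not isolated)
Conditions: n-Bu4NF, THF, 0 °C to rt; then DBU, rt; dilute aq. HCl work-up
Reagents that add atoms: none
Why: Fluoride desilylation unmasks the C8 ketone and releases the C20 acid by β-elimination of the silylethyl group, and base equilibration through the C8 enolate should move the C9 side chain to the equatorial β position (thermodynamic control).

Step 11
Reactants: 17 keto acid
Product: 18 methylene acid
Conditions: Ph3PCH3Br, KOC(CH3)3 (excess), toluene, 0 to 60 °C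
Reagents that add atoms: methylenetriphenylphosphorane, C=P(c1ccccc1)(c1ccccc1)c1ccccc1
Why: Wittig methylenation converts the C8 ketone into the C8=C17 exocyclic alkene; the carboxylate is inert and C9 already holds its thermodynamic configuration.

Step 12
Reactants: 18 methylene acid
Product: 20 C20 aldehyde, via acid chloride 19 (not isolated)
Conditions: Me2C=C(Cl)NMe2, CH2Cl2, 0 °C; then LiAlH(OtBu)3, THF, −78 °C
Reagents that add atoms: none
Why: Neutral acid chloride formation followed by hindered-hydride reduction of the acyl chloride should stop at the aldehyde and leave the methyl ester, the lactone and the alkene untouched.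

Step 13
Reactants: 20 C20 aldehyde
Product: 22 CNP0175906.1, via sulfoxide 21 (not isolated)
Conditions: m-CPBA (1.0 equiv), CH2Cl2, −78 °C; then toluene, 110 °C
Reagents that add atoms: none
Why: Sulfide oxidation and thermal sulfoxide syn-elimination toward the ring methylene C14 should give the conjugated endocyclic butenolide and erase the C13 centre.

Compound list
1 | 4-chlorobutanoyl chloride | ClCCCC(Cl)=O | starting material
2 | tributyl(vinyl)stannane | C=C[Sn](CCCC)(CCCC)CCCC | starting material
3 | 6-chlorohex-1-en-3-one | C=CC(=O)CCCCl | intermediate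
4 | (Z)-[(6-chlorohexa-1,3-dien-3-yl)oxy]tri(propan-2-yl)silane | C=C/C(O[Si](C(C)C)(C(C)C)C(C)C)=C/CCCl | intermediate
5 | 3-oxocyclohex-1-ene-1-carboxylic acid | O=C1CCCC(C(=O)O)=C1 | starting material
6 | 2-(trimethylsilyl)ethyl 3-oxocyclohex-1-ene-1-carboxylate | O=C1CCCC(C(=O)OCC[Si](C)(C)C)=C1 | intermediate
7 | cis-fused cycloadduct: 2-(trimethylsilyl)ethyl 1-(2-chloroethyl)-5-oxo-2-[tri(propan-2-yl)silyloxy]-1,4,4a,5,6,7,8,8a-octahydronaphthalene-8a-carboxylate; H-5 β (cis to the C10 ester), chloroethyl on C9 α | CC(C)[Si](C(C)C)(C(C)C)OC1=CC[C@H]2[C@](C(=O)OCC[Si](C)(C)C)(CCCC2=O)[C@@H]1CCCl | intermediate (not isolated)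
8 | trans-fused ketone: constitution of 7 with H-5 α (trans to the C10 ester), chloroethyl on C9 α | CC(C)[Si](C(C)C)(C(C)C)OC1=CC[C@@H]2[C@](C(=O)OCC[Si](C)(C)C)(CCCC2=O)[C@@H]1CCCl | intermediate
9 | Δ3 enol triflate: C4 trifluoromethanesulfonyloxy, C3=C4 and C7=C8 double bonds, C8 triisopropylsilyloxy, C10 2-(trimethylsilyl)ethyl ester β, H-5 α, chloroethyl on C9 α | CC(C)[Si](C(C)C)(C(C)C)OC1=CC[C@@H]2[C@](C(=O)OCC[Si](C)(C)C)(CCC=C2OS(=O)(=O)C(F)(F)F)[C@@H]1CCCl | intermediate
10 | Δ3 unsaturated diester: as 9 with a methoxycarbonyl group (C19) on C4 in place of the triflate | CC(C)[Si](C(C)C)(C(C)C)OC1=CC[C@@H]2[C@](C(=O)OCC[Si](C)(C)C)(CCC=C2C(=O)OC)[C@@H]1CCCl | intermediate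
11 | lithium ester enolate: C4=C19(OMe)OLi, C3 saturated, otherwise as 10 | CC(C)[Si](C(C)C)(C(C)C)OC1=CC[C@@H]2[C@](C(=O)OCC[Si](C)(C)C)(CCCC2=C(OC)O[Li])[C@@H]1CCCl | intermediate (not isolated)
12 | C4-methylated diester: C4 quaternary with methyl α and methyl ester β, C10 2-(trimethylsilyl)ethyl ester β, H-5 α, C8 silyl enol ether (C7=C8), chloroethyl on C9 α | CC(C)[Si](C(C)C)(C(C)C)OC1=CC[C@@H]2[C@](C(=O)OCC[Si](C)(C)C)(CCC[C@]2(C)C(=O)OC)[C@@H]1CCCl | intermediate
13 | 3-bromooxolan-2-one (α-bromo-γ-butyrolactone, racemic) | O=C1OCCC1Br | starting material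
14 | 3-(phenylsulfanyl)oxolan-2-one (racemic) | O=C1OCCC1Sc1ccccc1 | intermediate
15 | sulfanyl lactone: as 12 with the chloride replaced by a 2-oxo-3-(phenylsulfanyl)oxolan-3-yl group on C12 (both C13 epimers) | CC(C)[Si](C(C)C)(C(C)C)OC1=CC[C@@H]2[C@](C(=O)OCC[Si](C)(C)C)(CCC[C@]2(C)C(=O)OC)[C@@H]1CCC1(Sc2ccccc2)CCOC1=O | intermediate
16 | C9-epimeric keto acid: C8 ketone, C20 carboxylic acid β, C19 methyl ester β, H-5 α, side chain on C9 α | O=C1CC[C@@H]2[C@](C(=O)O)(CCC[C@]2(C)C(=O)OC)[C@@H]1CCC1(Sc2ccccc2)CCOC1=O | intermediate (not isolated)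
17 | keto acid: as 16 with the side chain on C9 β (equatorial) | O=C1CC[C@@H]2[C@](C(=O)O)(CCC[C@]2(C)C(=O)OC)[C@H]1CCC1(Sc2ccccc2)CCOC1=O | intermediate
18 | methylene acid: as 17 with C8=C17 exocyclic methylene in place of the ketone | C=C1CC[C@@H]2[C@](C(=O)O)(CCC[C@]2(C)C(=O)OC)[C@H]1CCC1(Sc2ccccc2)CCOC1=O | intermediate
19 | acid chloride: as 18 with C20 as carbonyl chloride | C=C1CC[C@@H]2[C@](C(Cl)=O)(CCC[C@]2(C)C(=O)OC)[C@H]1CCC1(Sc2ccccc2)CCOC1=O | intermediate (not isolated)
20 | C20 aldehyde: as 18 with C20 as formyl group | C=C1CC[C@@H]2[C@](C=O)(CCC[C@]2(C)C(=O)OC)[C@H]1CCC1(Sc2ccccc2)CCOC1=O | intermediate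
21 | sulfoxide: as 20 with phenylsulfinyl in place of phenylsulfanyl (mixture at C13 and sulfur) | C=C1CC[C@@H]2[C@](C=O)(CCC[C@]2(C)C(=O)OC)[C@H]1CCC1(S(=O)c2ccccc2)CCOC1=O | intermediate (not isolated)
22 | CNP0175906.1: methyl (1S,4aS,5S,8aR)-4a-formyl-1-methyl-6-methylidene-5-[2-(2-oxo-2,5-dihydrofuran-3-yl)ethyl]decahydronaphthalene-1-carboxylate | C=C1CC[C@@H]2[C@](C=O)(CCC[C@]2(C)C(=O)OC)[C@H]1CCC1=CCOC1=O | target

Total step count: 13
Longest linear sequence: 11 steps (steps 1, 2, 4, 5, 6, 7, 9, 10, 11, 12, 13)

Steps most likely to fail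

Step 4. Bond formation at the fully substituted C10 may be slow under the chiral catalyst, so that the diene is consumed by open-chain Michael addition or hydrolysis, and enantiofacial control may erode. The fallback sets out from 6 and 4 and runs the annulation as a stepwise Mukaiyama–Michael/intramolecular Mukaiyama–Michael sequence catalysed by HN(SO2CF3)2 (5 mol %, CH2Cl2, −78 to −40 °C; the silyl triflimide formed in the flask is the active catalyst), a mode that tolerates hindered acceptors. After DBU equilibration this should give the racemate, that is 8 together with the enantiomeric trans-fused ketone F2, formed through the enantiomeric cis-fused cycloadduct F1. The enantiomers are separated by preparative chromatography on a chiral stationary phase, and the route is re-entered at 8.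

Step 7. The hydride may attack the ester carbonyl or fail to add to the hindered enoate, and facial control in the methylation may erode at the higher temperature needed. The fallback sets out from 10: Mg turnings in MeOH (0 °C to rt) reduce the conjugated ester by electron transfer to the saturated diester F3 (either C4 epimer). F3 is then deprotonated with LiN(i-Pr)2 (THF, −78 °C) and methylated with MeI, which passes through the same enolate 11 and comes back at 12.

Step 11. The ylide may act only as a base: the γ-keto acid can close to its hydroxy-lactone form or be enolised, so that olefination stalls. The fallback sets out from 15 and changes the order of unmasking. Aqueous 1 M HCl in THF cleaves only the silyl enol ether and gives the C9-epimeric keto diester F4, which DBU equilibrates to the keto diester F5 with the silylethyl ester still in place. Wittig methylenation (Ph3PCH3Br, KOC(CH3)3, toluene) then gives the methylene diester F6, and n-Bu4NF (THF, rt) releases the acid, coming back at 18.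

Further compounds
F1 | step 4 | enantiomeric cis-fused cycloadduct (mirror image of 7, not isolated) | CC(C)[Si](C(C)C)(C(C)C)OC1=CC[C@@H]2[C@@](C(=O)OCC[Si](C)(C)C)(CCCC2=O)[C@H]1CCCl
F2 | step 4 | enantiomeric trans-fused ketone (mirror image of 8) | CC(C)[Si](C(C)C)(C(C)C)OC1=CC[C@H]2[C@@](C(=O)OCC[Si](C)(C)C)(CCCC2=O)[C@H]1CCCl
F3 | step 7 | saturated diester (10 with C3–C4 reduced, both C4 epimers) | CC(C)[Si](C(C)C)(C(C)C)OC1=CC[C@@H]2[C@](C(=O)OCC[Si](C)(C)C)(CCCC2C(=O)OC)[C@@H]1CCCl
F4 | step 11 | C9-epimeric keto diester (C8 ketone, silylethyl ester retained, side chain α, not isolated) | O=C1CC[C@@H]2[C@](C(=O)OCC[Si](C)(C)C)(CCC[C@]2(C)C(=O)OC)[C@@H]1CCC1(Sc2ccccc2)CCOC1=O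
F5 | step 11 | keto diester (as F4 with the side chain β) | O=C1CC[C@@H]2[C@](C(=O)OCC[Si](C)(C)C)(CCC[C@]2(C)C(=O)OC)[C@H]1CCC1(Sc2ccccc2)CCOC1=O
F6 | step 11 | methylene diester (as F5 with C8=C17 methylene) | C=C1CC[C@@H]2[C@](C(=O)OCC[Si](C)(C)C)(CCC[C@]2(C)C(=O)OC)[C@H]1CCC1(Sc2ccccc2)CCOC1=O
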